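(The constants used here are assumed; what happens was integrated by code.)

Count the turns.

    catalyst intermediate B → released group + catalyst intermediate C (k1 = 1.1 s⁻¹)
    catalyst intermediate C ⇌ catalyst intermediate D (K2 = 60, k2 = 83 s⁻¹)
    catalyst intermediate D ⇌ free catalyst + target (K3 = 0.028 M, k3 = 7.1 s⁻¹)
    scavenger + released group → scavenged by-product (k4 = 3.6 L mol⁻¹ s⁻¹)
    coupling partner + released group ⇌ idle adduct, settled at all times (K5 = 30 L mol⁻¹)
    starting material + catalyst intermediate A ⇌ catalyst intermediate B (K6 = 110 L mol⁻¹, k6 = 61 L mol⁻¹ s⁻¹)
    coupling partner + free catalyst → catalyst intermediate A (k7 = 370 L mol⁻¹ s⁻¹)

| setting | Sunday's | Saturday's |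
|---|---|---|
| starting material | 0.020 M | 0.020 M |
| coupling partner | 1.00 equiv | 1.00 equiv |
| scavenger | 1.20 equiv | 1.60 equiv |
| free catalyst | 2.2 mol% | 2.2 mol% |
| time | 4.0 min | 4.0 min |
1. part of the starting material that has reacted at the end, Sunday's
2. part of the starting material that has reacted at the end, Saturday's
3. what raising the equivalents of scavenger from its lowest to its highest value here does to the part of the starting material that has reacted (changes below 5 percentage points count as none) (it falls / it rises / no change)
- amounts and yields of released group count idle adduct too
- run time (Sunday's): 4.0 min

Two chemists dispute what 4.0 min buys. In Sunday's and Saturday's, each catalyst must go round 45.5 times to use up the starting material, so both begin by pricing one round. Steps 1 and 3, taken forward, cost 1.05 s together, however much reagent is left. At the charge, taking up coupling partner costs 0.135 s, and binding starting material costs 1.23 s, returns from catalyst intermediate B to catalyst intermediate A included. Step 2, at 0.0120 s, is passed over. The sum, 2.42 s, is the turn time, the mean time of one round at the charged concentrations.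

The first chemist keeps that pace: 4.0 min allows 99.2 turns, more than the 45.5 owed, so she expects 100 percent reacted by 1.84 min.

The second, whose side I take, answers that the two reagent-dependent costs stretch as the reagents fall, in inverse proportion to the part left, since both were charged equally. Adding up the turns, loading times time equals the fixed cost times the part reacted, plus the stretching cost times the natural logarithm of charge over what is left. Loading times time is 5.28 s, so, with the part reacted put at one on the right, about 4.54% stays and 95.5% reacts.

Neither expects the scavenger to count. Released group appears once per turn and leaves by step 4, so at the charged pace and with scavenger as charged it balances near 0.00211 M in Sunday's. The idle adduct then stands at about 6.32% of the free coupling partner, and that touches a stage of 0.135 s, far shorter than the whole turn.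

The forecast stands on the second side, a little below my figure, with 94% for Sunday's, 94.5% for Saturday's and no change, saying “the falling reactant concentrations and mild product inhibition slow it”.

The simulation gives 94.5% for Sunday's and 94.5% for Saturday's, no change, with a shift of 0.04 percentage points. Sunday's ended with 5.5% of its starting material unbound, against my 4.54%. It still held 27.1% at 2.00 min, later than the first chemist's finish; the end she expected is approached at ten times the time, with 99.9% reacted in Sunday's by 40.0 min. The neighbour, Saturday's with 8.8 mol% of free catalyst, owes 11.4 turns, and the second reckoning leaves <0.001%. That flask reacted 99.4%, and at 4.00 min it held 0% of its coupling partner and 0.632% of its starting material unbound, more than that reckoning left.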